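**Retrosynthetic overview**
- Feature: the ten-membered carbocycle (C1–C10) carries at C7 the 2-propenyl unit C11(=C13)–C12 next to the C8 carbinol, a homoallylic alcohol array. It is cut at C7–C8 into a C8 aldehyde and an allylstannane with tin on C13 (open chain 21).
- Forward, BF3-promoted SE2′ closure of 21 forms the carbocycle together with C7 and C8 (22). The γ-lactone comes last: O8 angeloylation, acid removal of acetonide and silyl ether, oxidative lactonisation of C12 onto O6.
- 21 is built on L-tartrate acetonide (C4–C7, stereocentres C5 and C6): Weinreb ketone synthesis and methylenation (C1–C3, C15), Baylis–Hillman/acetate/stannylcopper SN2′/reduction (C11–C13), Wittig reaction with a lactone ylide followed by ring opening and oxidation (C8–C10, C14).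
- Ring order: dioxolane (protecting ring, present from the start), ten-membered carbocycle (step 16), γ-lactone (step 19).

Key step: step 16

Numbering: germacranolide numbering is used throughout (ring C1–C10; C11–C13 the lactone carbons, C12 the carbonyl and C13 the methylene; C14 the ester carbon on C10; C15 the methylene on C4).
Assumption: the two C7 epimers formed in step 6 are carried together, because C7 becomes trigonal in step 8.

**Route**

Step 1
Reactants: 1 dimethyl 2,3-O-isopropylidene-L-tartrate
Product: 2 bis-Weinreb amide of the tartrate acetonide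
Conditions: MeNH(OMe)·HCl, i-PrMgCl, THF, −20 to 0 °C
Reagents that add atoms: N,O-dimethylhydroxylamine hydrochloride, CNOC.Cl
Why: Aminolysis of both esters by the chloromagnesium amide of N,O-dimethylhydroxylamine (Weinreb amide formation) is fast at low temperature and leaves the trans-dioxolane stereocentres untouched.

Step 2
Reactants: 3 3-bromopropan-1-ol
Product: 4 (3-bromopropoxy)triethylsilane
Conditions: Et3SiCl, imidazole, CH2Cl2, 0 °C
Reagents that add atoms: chlorotriethylsilane, CC[Si](Cl)(CC)CC
Why: Imidazole-mediated O-silylation of a primary alcohol gives a triethylsilyl ether that can later be cleaved in the presence of a tert-butyldimethylsilyl ether.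

Step 3
Reactants: 2 bis-Weinreb amide; 4 (3-bromopropoxy)triethylsilane
Product: 6 keto Weinreb amide (C1–C4 chain attached; C4 ketone), via Grignard reagent 5 (not isolated)
Conditions: 4, Mg, THF, rt; then 2, THF, −20 to 0 °C; aq. NH4Cl
Reagents that add atoms: none
Why: Weinreb ketone synthesis in which the Grignard reagent adds to one of the two homotopic amides of the C2-symmetric substrate and the chelated tetrahedral magnesium intermediate resists both collapse and a second addition at low temperature, so the monoketone should result on quench.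

Step 4
Reactants: 6 keto Weinreb amide
Product: 7 methylene Weinreb amide (C4=C15 in place)
Conditions: Ph3PCH3Br, KN(SiMe3)2, THF, 0 °C; then 6, 0 °C to rt
Reagents that add atoms: methyltriphenylphosphonium bromide, C[P+](c1ccccc1)(c1ccccc1)c1ccccc1.[Br-]
Why: Wittig methylenation converts the ketone into the C4=C15 methylene faster than the ylide attacks the Weinreb amide, and the trans-dioxolane is the thermodynamically preferred arrangement should C5 enolise.

Step 5
Reactants: 7 methylene Weinreb amide
Product: 8 C7 aldehyde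
Conditions: i-Bu2AlH, THF, −78 °C; aq. KNaC4H4O6
Reagents that add atoms: none
Why: Reduction of a Weinreb amide with i-Bu2AlH stops at the chelated aluminium hemiaminal, which releases the aldehyde only on work-up.

Step 6
Reactants: 8 C7 aldehyde; 9 methyl acrylate
Product: 10 Baylis–Hillman alcohol (C7 epimer mixture)
Conditions: 9 (excess), DABCO (0.5 equiv), neat, rt
Reagents that add atoms: none
Why: Morita–Baylis–Hillman reaction in which the DABCO–acrylate zwitterion adds to the activated α-alkoxy aldehyde to form C7–C11; the new C7 carbinol centre forms as an epimer mixture that does not matter because C7 becomes trigonal in step 8.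

Step 7
Reactants: 10 Baylis–Hillman alcohol
Product: 11 Baylis–Hillman acetate
Conditions: Ac2O, Et3N, DMAP (cat.), CH2Cl2, 0 °C
Reagents that add atoms: acetic anhydride, CC(=O)OC(C)=O
Why: DMAP-catalysed acetylation turns the secondary allylic hydroxyl into the leaving group needed for the SN2′ step.

Step 8
Reactants: 11 Baylis–Hillman acetate
Product: 12 (Z)-2-(stannylmethyl) enoate
Conditions: Bu3SnH, LiN(i-Pr)2, THF, 0 °C; CuBr·SMe2, −78 °C; then 11, −78 °C
Reagents that add atoms: tributyltin hydride, CCCC[SnH](CCCC)CCCC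
Why: SN2′ substitution (conjugate addition–elimination) of the Baylis–Hillman acetate by the stannylcopper reagent places tin on C13 and should give the trisubstituted C7=C11 alkene with C6 trans to the ester, the usual outcome for acrylate-derived acetates (Z by the CIP rules because CH2Sn outranks CO2Me).

Step 9
Reactants: 12 (Z)-2-(stannylmethyl) enoate
Product: 13 C12 allylic alcohol
Conditions: i-Bu2AlH, CH2Cl2, −78 °C; aq. KNaC4H4O6
Reagents that add atoms: none
Why: 1,2-Reduction of the conjugated ester with i-Bu2AlH gives the allylic alcohol and leaves the allylstannane, the silyl ether and the alkene geometry intact.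

Step 10
Reactants: 13 C12 allylic alcohol
Product: 14 C12 tert-butyldimethylsilyl ether
Conditions: t-BuMe2SiCl, imidazole, DMF, 0 °C to rt
Reagents that add atoms: tert-butyldimethylsilyl chloride, CC(C)(C)[Si](C)(C)Cl
Why: Imidazole-mediated silylation masks the C12 oxygen so that O8 will later be the only free hydroxyl.

Step 11
Reactants: 14 C12 tert-butyldimethylsilyl ether
Product: 15 C1 alcohol
Conditions: PPTS (cat.), MeOH/CH2Cl2, 0 °C
Reagents that add atoms: none
Why: Acid-catalysed methanolysis cleaves the primary triethylsilyl ether much faster than the tert-butyldimethylsilyl ether, and pyridinium tosylate is too weak an acid to protodestannylate the allylstannane or open the acetonide at 0 °C.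

Step 12
Reactants: 15 C1 alcohol
Product: 16 C1 aldehyde
Conditions: Dess–Martin periodinane, NaHCO3, CH2Cl2, 0 °C to rt
Reagents that add atoms: none
Why: Dess–Martin oxidation under bicarbonate buffer gives the aldehyde under neutral conditions that the allylstannane should tolerate.

Step 13
Reactants: 16 C1 aldehyde; 17 α-(triphenylphosphoranylidene)-γ-butyrolactone
Product: 18 (E)-α-alkylidene-γ-butyrolactone
Conditions: 17, CH2Cl2, rt
Reagents that add atoms: none
Why: Wittig olefination with the stabilised lactone ylide forms C1=C10 with the chain trans to the carbonyl (E), which is the geometry that puts C2 cis to C9, and brings in C8, C9, C10 and C14.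

Step 14
Reactants: 18 (E)-α-alkylidene-γ-butyrolactone
Product: 20 γ-hydroxy methyl ester, via potassium carboxylate 19 (not isolated)
Conditions: KOH (1 equiv), THF/MeOH/H2O, 0 °C to rt; evaporate; MeI, DMF, rt
Reagents that add atoms: potassium hydroxide, [K+].[OH-]; iodomethane, CI
Why: Saponification opens the lactone by acyl–oxygen cleavage and SN2 O-methylation of the carboxylate in DMF fixes the open form as the methyl ester under neutral conditions that disfavour relactonisation, without touching the E geometry.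

Step 15
Reactants: 20 γ-hydroxy methyl ester
Product: 21 allylstannane aldehyde (cyclisation precursor)
Conditions: Dess–Martin periodinane, NaHCO3, CH2Cl2, 0 °C
Reagents that add atoms: none
Why: Buffered Dess–Martin oxidation converts the primary C8 alcohol into the aldehyde without a base strong enough to move the C1=C10 bond into conjugation with it; the β,γ-unsaturated aldehyde is used at once.

Step 16
Reactants: 21 allylstannane aldehyde
Product: 22 ten-membered 8-hydroxy carbocycle
Conditions: BF3·OEt2 (3 equiv), CH2Cl2, −78 °C, 21 added slowly to 0.002 M; aq. NaHCO3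
Reagents that add atoms: none
Why: BF3 binds the C8 aldehyde and the allylstannane attacks through C7 in an open anti-SE2′ transition state, with the C13–Sn bond parallel to the π system and tin leaving from C13 as Bu3SnF, so that the C7–C8 bond, the C11=C13 methylene and the carbocycle form in one event; the closest known reaction type is the Lewis acid-promoted intramolecular allylstannane–aldehyde addition used for macrocyclisation. The ten-membered ring (C1–C10) closes by 10-exo-trig attack of C7 on the carbonyl carbon C8, with C11 left outside the ring. C7 (R) is controlled by the C6 stereocentre: allylic 1,3-strain with the cis CH2SnBu3 group holds H6 in the alkene plane and the aldehyde adds to the face anti to the C6–O bond, which gives the trans relation of O6 and C11 on the ring. C8 (R) is controlled relative to C7 by the open arrangement of the C=O and C7=C11 bonds, which places O8 syn to C6 (cis to C11 on the ring) and should do so from either alkene geometry. The step needs ring closure to outrun intermolecular allylation, which high dilution, the trans-acetonide and the cis arrangement of C9 and C2 on C10=C1 favour, and it needs the aldehyde to react in preference to the enoate, which holds because only the aldehyde is activated by BF3 at −78 °C.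

Step 17
Reactants: 22 ten-membered 8-hydroxy carbocycle; 23 angelic acid
Product: 24 8-O-angelate
Conditions: 23, 2,4,6-trichlorobenzoyl chloride, Et3N, toluene, rt; then 22, 80 °C
Reagents that add atoms: none
Why: Yamaguchi-type esterification through the mixed 2,4,6-trichlorobenzoic anhydride without DMAP acylates the only free hydroxyl (O8) and is the acylation mode that keeps the Z geometry of the angelate; C8 keeps its configuration because the C8–O bond is not broken.

Step 18
Reactants: 24 8-O-angelate
Product: 25 5,6,12-triol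
Conditions: aq. HCl (1 M), THF, rt
Reagents that add atoms: none
Why: Dilute aqueous acid hydrolyses the isopropylidene acetal and the primary silyl ether in one operation, while the two esters and the exocyclic alkenes should survive.

Step 19
Reactants: 25 5,6,12-triol
Product: 28 CNP0163095.1 (target), via hydroxy enal 26 (not isolated), via lactol 27 (not isolated)
Conditions: TEMPO (cat.), PhI(OAc)2, CH2Cl2, rt
Reagents that add atoms: none
Why: TEMPO/PhI(OAc)2 oxidative lactonisation, in which the primary allylic C12 alcohol is oxidised in preference to the secondary C5 hydroxyl, the enal closes with the C6 hydroxyl to the five-membered lactol (5-exo-trig at the carbonyl) and a second oxidation gives the α-methylene-γ-lactone.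

**Compound list**

1 | dimethyl (4R,5R)-2,2-dimethyl-1,3-dioxolane-4,5-dicarboxylate (dimethyl 2,3-O-isopropylidene-L-tartrate) | COC(=O)[C@@H]1OC(C)(C)O[C@H]1C(=O)OC | starting material
2 | (4R,5R)-N4,N5-dimethoxy-N4,N5,2,2-tetramethyl-1,3-dioxolane-4,5-dicarboxamide | CON(C)C(=O)[C@@H]1OC(C)(C)O[C@H]1C(=O)N(C)OC | intermediate
3 | 3-bromopropan-1-ol | OCCCBr | starting material
4 | (3-bromopropoxy)triethylsilane | CC[Si](CC)(CC)OCCCBr | intermediate
5 | [3-(triethylsilyloxy)propyl]magnesium bromide | CC[Si](CC)(CC)OCCC[Mg]Br | intermediate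
6 | (4R,5R)-N-methoxy-N,2,2-trimethyl-5-[4-(triethylsilyloxy)butanoyl]-1,3-dioxolane-4-carboxamide | CC[Si](CC)(CC)OCCCC(=O)[C@@H]1OC(C)(C)O[C@H]1C(=O)N(C)OC | intermediate
7 | (4R,5S)-N-methoxy-N,2,2-trimethyl-5-[5-(triethylsilyloxy)pent-1-en-2-yl]-1,3-dioxolane-4-carboxamide | CC[Si](CC)(CC)OCCCC(=C)[C@@H]1OC(C)(C)O[C@H]1C(=O)N(C)OC | intermediate
8 | (4R,5S)-2,2-dimethyl-5-[5-(triethylsilyloxy)pent-1-en-2-yl]-1,3-dioxolane-4-carbaldehyde | CC[Si](CC)(CC)OCCCC(=C)[C@@H]1OC(C)(C)O[C@H]1C=O | intermediate
9 | methyl acrylate | C=CC(=O)OC | starting material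
10 | methyl 2-{hydroxy[(4S,5S)-2,2-dimethyl-5-(5-triethylsilyloxypent-1-en-2-yl)-1,3-dioxolan-4-yl]methyl}prop-2-enoate (both C7 epimers) | CC[Si](CC)(CC)OCCCC(=C)[C@@H]1OC(C)(C)O[C@H]1C(O)C(=C)C(=O)OC | intermediate
11 | methyl 2-{acetoxy[(4R,5S)-2,2-dimethyl-5-(5-triethylsilyloxypent-1-en-2-yl)-1,3-dioxolan-4-yl]methyl}prop-2-enoate (both C7 epimers) | CC[Si](CC)(CC)OCCCC(=C)[C@@H]1OC(C)(C)O[C@H]1C(OC(C)=O)C(=C)C(=O)OC | intermediate
12 | methyl (2Z)-3-{(4S,5S)-2,2-dimethyl-5-[5-(triethylsilyloxy)pent-1-en-2-yl]-1,3-dioxolan-4-yl}-2-[(tributylstannyl)methyl]prop-2-enoate | CC[Si](CC)(CC)OCCCC(=C)[C@@H]1OC(C)(C)O[C@H]1/C=C(/C(=O)OC)C[Sn](CCCC)(CCCC)CCCC | intermediate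
13 | (2Z)-3-{(4S,5S)-2,2-dimethyl-5-[5-(triethylsilyloxy)pent-1-en-2-yl]-1,3-dioxolan-4-yl}-2-[(tributylstannyl)methyl]prop-2-en-1-ol | CC[Si](CC)(CC)OCCCC(=C)[C@@H]1OC(C)(C)O[C@H]1/C=C(/CO)C[Sn](CCCC)(CCCC)CCCC | intermediate
14 | tert-butyldimethylsilyl ether of 13 (C12–OSiMe2t-Bu; C1–OSiEt3 retained; Z at C7=C11) | CC[Si](CC)(CC)OCCCC(=C)[C@@H]1OC(C)(C)O[C@H]1/C=C(/CO[Si](C)(C)C(C)(C)C)C[Sn](CCCC)(CCCC)CCCC | intermediate
15 | 4-{(4S,5S)-5-[(1Z)-3-(tert-butyldimethylsilyloxy)-2-[(tributylstannyl)methyl]prop-1-en-1-yl]-2,2-dimethyl-1,3-dioxolan-4-yl}pent-4-en-1-ol | OCCCC(=C)[C@@H]1OC(C)(C)O[C@H]1/C=C(/CO[Si](C)(C)C(C)(C)C)C[Sn](CCCC)(CCCC)CCCC | intermediate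
16 | 4-{(4S,5S)-5-[(1Z)-3-(tert-butyldimethylsilyloxy)-2-[(tributylstannyl)methyl]prop-1-en-1-yl]-2,2-dimethyl-1,3-dioxolan-4-yl}pent-4-enal | O=CCCC(=C)[C@@H]1OC(C)(C)O[C@H]1/C=C(/CO[Si](C)(C)C(C)(C)C)C[Sn](CCCC)(CCCC)CCCC | intermediate
17 | 3-(triphenyl-λ5-phosphanylidene)oxolan-2-one | O=C1OCCC1=P(c1ccccc1)(c1ccccc1)c1ccccc1 | starting material
18 | (3E)-3-(4-{(4S,5S)-5-[(1Z)-3-(tert-butyldimethylsilyloxy)-2-[(tributylstannyl)methyl]prop-1-en-1-yl]-2,2-dimethyl-1,3-dioxolan-4-yl}pent-4-en-1-ylidene)oxolan-2-one | O=C1OCC/C1=C\CCC(=C)[C@@H]2OC(C)(C)O[C@H]2/C=C(/CO[Si](C)(C)C(C)(C)C)C[Sn](CCCC)(CCCC)CCCC | intermediate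
19 | potassium (2E)-6-{(4S,5S)-5-[(1Z)-3-(tert-butyldimethylsilyloxy)-2-[(tributylstannyl)methyl]prop-1-en-1-yl]-2,2-dimethyl-1,3-dioxolan-4-yl}-2-(2-hydroxyethyl)hepta-2,6-dienoate | OCC/C(C(=O)[O-])=C\CCC(=C)[C@@H]1OC(C)(C)O[C@H]1/C=C(/CO[Si](C)(C)C(C)(C)C)C[Sn](CCCC)(CCCC)CCCC.[K+] | intermediate
20 | methyl (2E)-6-{(4S,5S)-5-[(1Z)-3-(tert-butyldimethylsilyloxy)-2-[(tributylstannyl)methyl]prop-1-en-1-yl]-2,2-dimethyl-1,3-dioxolan-4-yl}-2-(2-hydroxyethyl)hepta-2,6-dienoate | OCC/C(C(=O)OC)=C\CCC(=C)[C@@H]1OC(C)(C)O[C@H]1/C=C(/CO[Si](C)(C)C(C)(C)C)C[Sn](CCCC)(CCCC)CCCC | intermediate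
21 | methyl (2E)-6-{(4S,5S)-5-[(1Z)-3-(tert-butyldimethylsilyloxy)-2-[(tributylstannyl)methyl]prop-1-en-1-yl]-2,2-dimethyl-1,3-dioxolan-4-yl}-2-(2-oxoethyl)hepta-2,6-dienoate | O=CC/C(C(=O)OC)=C\CCC(=C)[C@@H]1OC(C)(C)O[C@H]1/C=C(/CO[Si](C)(C)C(C)(C)C)C[Sn](CCCC)(CCCC)CCCC | intermediate
22 | methyl (5S,6S,7R,8R)-12-(tert-butyldimethylsilyloxy)-8-hydroxy-5,6-(isopropylidenedioxy)germacra-1(10)E,4(15),11(13)-trien-14-oate | O[C@@H]1C/C(C(=O)OC)=C\CCC(=C)[C@@H]2OC(C)(C)O[C@H]2[C@@H]1C(=C)CO[Si](C)(C)C(C)(C)C | intermediate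
23 | angelic acid, (2Z)-2-methylbut-2-enoic acid | C/C=C(/C)C(=O)O | starting material
24 | methyl (5S,6S,7R,8R)-8-(angeloyloxy)-12-(tert-butyldimethylsilyloxy)-5,6-(isopropylidenedioxy)germacra-1(10)E,4(15),11(13)-trien-14-oate | C/C=C(/C)C(=O)O[C@@H]1C/C(C(=O)OC)=C\CCC(=C)[C@@H]2OC(C)(C)O[C@H]2[C@@H]1C(=C)CO[Si](C)(C)C(C)(C)C | intermediate
25 | methyl (5S,6S,7S,8R)-8-(angeloyloxy)-5,6,12-trihydroxygermacra-1(10)E,4(15),11(13)-trien-14-oate (C7 unchanged in space; its descriptor changes with the priorities) | C/C=C(/C)C(=O)O[C@@H]1C/C(C(=O)OC)=C\CCC(=C)[C@H](O)[C@@H](O)[C@@H]1C(=C)CO | intermediate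
26 | methyl (5S,6S,7S,8R)-8-(angeloyloxy)-5,6-dihydroxy-12-oxogermacra-1(10)E,4(15),11(13)-trien-14-oate | C/C=C(/C)C(=O)O[C@@H]1C/C(C(=O)OC)=C\CCC(=C)[C@H](O)[C@@H](O)[C@@H]1C(=C)C=O | intermediate
27 | 6,12-lactol of 26 (12-hydroxy-6,12-epoxy compound; C12 epimers; 5S,6S,7R,8R) | C=C1C(O)O[C@H]2[C@H]1[C@H](OC(=O)/C(C)=C\C)C/C(C(=O)OC)=C\CCC(=C)[C@@H]2O | intermediate
28 | CNP0163095.1, methyl (5S,6S,7R,8R)-8-(angeloyloxy)-5-hydroxygermacra-1(10)E,4(15),11(13)-trien-12,6-olid-14-oate | C=C1C(=O)O[C@H]2[C@H]1[C@H](OC(=O)/C(C)=C\C)C/C(C(=O)OC)=C\CCC(=C)[C@@H]2O | target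

**Step count and risks**

Total: 19 steps. Longest linear sequence: 18 steps (1 to 28 through steps 1 and 3–19).

Steps most likely to fail:

1. Step 16. Intermolecular allylation may outrun closure of the ten-membered ring, adventitious acid may protodestannylate the allylstannane, or the C7/C8 relation may come out wrong because the ring forces a transition state other than the open one. The fallback replaces the open Lewis acid closure by a chromium-mediated closure through a cyclic transition state, a mode known for ten-membered carbocycles. It sets out from 21, which is treated with I2 in CH2Cl2 at −78 °C to give the allylic iodide aldehyde F1 (either allylic isomer leads to the same allylchromium species). F1 is closed with CrCl2 in THF at high dilution (intramolecular Nozaki–Hiyama allylation) to the carbinol F2, expected from the chair transition state to be the 7,8-anti isomer, that is the C8 epimer of 22. Mitsunobu esterification of F2 with angelic acid 23 (PPh3, diisopropyl azodicarboxylate, toluene) inverts C8 and comes back to the route at 24.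

2. Step 14. The γ-hydroxy ester may relactonise during alkylation or work-up, or hydroxide may add in conjugate fashion to the alkylidene lactone. The fallback never passes through the lactone and sets out from aldehyde 16. 2-Iodoethanol is silylated (Et3SiCl, imidazole) to (2-iodoethoxy)triethylsilane F3, which alkylates trimethyl phosphonoacetate (NaH, DMF) to the phosphonate F4. Horner–Wadsworth–Emmons reaction of F4 with 16 (NaH, THF, 0 °C) should give the triethylsilyl-protected (E)-enoate F5 after removal of the minor Z isomer. PPTS in MeOH/CH2Cl2 at 0 °C, as in step 11, frees the alcohol and comes back to the route at 20, which goes straight into step 15.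

3. Step 19. The lactol may close onto O5 in place of O6 and lead to the δ-lactone, or the allylic C5 carbinol may be over-oxidised. The fallback oxidises C12 while O5 and O6 are still tied in the acetonide and sets out from 24. HF·pyridine buffered with pyridine in THF removes only the silyl group to give the C12 alcohol F6. MnO2 in CH2Cl2 gives the enal F7, and Pinnick oxidation (NaClO2, NaH2PO4, 2-methylbut-2-ene, t-BuOH/H2O) gives the acid F8. Aqueous HCl in THF then cleaves the acetonide, and the dihydroxy acid should lactonise under thermodynamic control to the five-membered lactone, coming back to the route at 28.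

**Further compounds**

F1 | step 16 | methyl (2E)-6-{(4S,5S)-5-[(1Z)-3-(tert-butyldimethylsilyloxy)-2-(iodomethyl)prop-1-en-1-yl]-2,2-dimethyl-1,3-dioxolan-4-yl}-2-(2-oxoethyl)hepta-2,6-dienoate | O=CC/C(C(=O)OC)=C\CCC(=C)[C@@H]1OC(C)(C)O[C@H]1/C=C(/CO[Si](C)(C)C(C)(C)C)CI
F2 | step 16 | methyl (5S,6S,7R,8S)-12-(tert-butyldimethylsilyloxy)-8-hydroxy-5,6-(isopropylidenedioxy)germacra-1(10)E,4(15),11(13)-trien-14-oate (C8 epimer of 22) | O[C@H]1C/C(C(=O)OC)=C\CCC(=C)[C@@H]2OC(C)(C)O[C@H]2[C@@H]1C(=C)CO[Si](C)(C)C(C)(C)C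
F3 | step 14 | (2-iodoethoxy)triethylsilane | CC[Si](CC)(CC)OCCI
F4 | step 14 | methyl 2-(dimethoxyphosphoryl)-4-(triethylsilyloxy)butanoate | COC(=O)C(CCO[Si](CC)(CC)CC)P(=O)(OC)OC
F5 | step 14 | triethylsilyl ether of 20 | CC[Si](CC)(CC)OCC/C(C(=O)OC)=C\CCC(=C)[C@@H]1OC(C)(C)O[C@H]1/C=C(/CO[Si](C)(C)C(C)(C)C)C[Sn](CCCC)(CCCC)CCCC
F6 | step 19 | methyl (5S,6S,7R,8R)-8-(angeloyloxy)-12-hydroxy-5,6-(isopropylidenedioxy)germacra-1(10)E,4(15),11(13)-trien-14-oate | C/C=C(/C)C(=O)O[C@@H]1C/C(C(=O)OC)=C\CCC(=C)[C@@H]2OC(C)(C)O[C@H]2[C@@H]1C(=C)CO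
F7 | step 19 | 12-aldehyde corresponding to F6 | C/C=C(/C)C(=O)O[C@@H]1C/C(C(=O)OC)=C\CCC(=C)[C@@H]2OC(C)(C)O[C@H]2[C@@H]1C(=C)C=O
F8 | step 19 | 12-carboxylic acid corresponding to F6 | C/C=C(/C)C(=O)O[C@@H]1C/C(C(=O)OC)=C\CCC(=C)[C@@H]2OC(C)(C)O[C@H]2[C@@H]1C(=C)C(=O)O
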